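**Remarks on the chemistry.** The (1S,2R)-cis-dihydrodiol of toluene (1) is taken as a purchasable product of microbial dihydroxylation. Acetal 2 is used as the mixture of epimers at the acetal carbon, because that centre disappears in step 2. Atom labels follow germacrane numbering: ring carbons C1–C10, lactone carbons C11–C13 (C12 carbonyl, C13 exocyclic methylene), C14 the methyl on C10, C15 the methyl on C4. Ring A is C3, C4, C5, C6, C7, C8; ring B is C8, C9, C10, C1, C2, C3.

## Analysis of the target

The target is a ten-membered carbocycle with two Z trisubstituted alkenes (C1=C10 and C4=C5) and an α-methylene-γ-butyrolactone cis-fused across C6–C7. It has five ring stereocentres, C3 (S, acetate), C6 (R), C7 (R), C8 (S, ester) and C9 (R, free hydroxyl), plus the (2R,3R)-2,3-dimethyloxirane-2-carboxylate on O8. H6 and H7 are cis, the C8 and C9 oxygens are anti along the C7–C10 chain, and C3 is isolated from the C6–C9 array by the C4=C5 alkene. The sensitive groups are the α-methylene lactone (a Michael acceptor), the epoxide, an allylic acetate, and an ester next to a free hydroxyl, where acyl migration from O8 to O9 is possible. The difficulty lies in closing a medium ring with two Z trisubstituted alkenes, in setting four contiguous stereocentres on a flexible ring, and in telling three ring oxygens apart. The strategy rests on one feature: C3 and C8 both carry oxygen and sit 1,6 across the ring. A bond between them divides the ring into ring A and ring B, two cyclohexenes that each hold one alkene as an ordinary cis ring alkene. The target can therefore be read as the ring-expanded form of a cis-fused bicyclic 3,8-diol.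

## Retrosynthetic reasoning

**Ester and protecting group at the end.** Target 38 is traced to PMB ether 37, so that the last step is a neutral oxidative deprotection that cannot move the C8 ester to O9. The C8–O ester bond of 37 is cut to alcohol 30 and epoxy acid 35. The epoxide is made on the small acid, because epoxidising an angelate on the ring would have to compete with three other alkenes. Acid 35 goes back through epoxy alcohol 33 and allylic alcohol 32 to angelic acid 31, where a tartrate-controlled epoxidation sets both epoxide centres.

**The two carbinols.** Acetate 30 comes from diol 29, and 29 from keto alcohol 28 and diketone 27. The C8 carbinol is set first, by chelation between the C8 carbonyl and the C9 ether, which gives the required anti relationship. The C3 carbinol is then set by a chiral oxazaborolidine, because nothing in the ring can be trusted to control it. Acetylating C3 before esterifying C8 means the hindered esterification is run on a substrate that has no enolisable ketone left.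

**The key disconnection.** In 27 the C3 and C8 carbonyls are reconnected as a C3–C8 bond, giving the cis-fused bicyclic diol 25. No other cut removes the medium ring and the question of alkene geometry at once: ring A and ring B are six-membered, so both alkenes are necessarily cis. The forward reaction has only to cleave a ditertiary cis-glycol chemoselectively.

**The exocyclic methylene.** C13 is removed from 25 to give 22. It is put on at this stage because enolate chemistry after the scission would meet two ketones, and later two more esters, whereas in 22 only two inert tertiary hydroxyls accompany the lactone. Compounds 25 and 27 therefore carry the methylene as a spectator.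

**Ring A.** The C7–C8 bond of 22 is cut to keto butenolide 20, for a reductive ketyl addition to the butenolide. This places the new bond at a hindered ketone without an intermolecular addition and produces the tertiary C8 hydroxyl directly. C7 can only bond on the face of the tether that reaches it from C6, so the cis lactone fusion and the configuration of C7 follow from C6 alone. The C3 and C8 configurations are free to vary, since both are erased in the scission.

**Butenolide and C8 ketone.** Butenolide 20 is opened at C7=C11 to acrylate 19 (ring-closing metathesis). Ketone 19 comes from alcohol 18, the acrylate from triol 17, and 17 from bis-silyl ether 16. A ring B intermediate with carbonyls at C3 and C8 together is avoided throughout, because such a dione would enolise and aromatise. The two carbonyls are unmasked one after the other.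

**C3–C4 bond.** Carbinol 16 is cut between C3 and C4 to ring B ketone 6 and alkenyl iodide 13. The Z geometry of C4=C5 is fixed in 13 before the coupling, and an organocerium reagent is planned because 6 enolises easily.

**The alkenyl iodide.** Iodide 13 goes back through resolved alcohol 12 and racemate 11 to enynol 9, made from acrolein 7 and alkynyl Grignard reagent 8. A directed trans-hydroalumination sets the alkene geometry and a kinetic resolution sets C6.

**Ring B.** Ketone 6 is traced through vinyl epoxide 5 and epoxy alcohol 4 to dienol 3, acetal 2 and arene diol 1. C9 is the microbial stereocentre. The acetal opening distinguishes O8 from O9, and the free O8 hydroxyl then directs oxygen to C3.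

## Alternatives that were turned down

**Alternative 1:** The lactone ring is disconnected at C7–C11, together with the C8–O bond, on an intact ten-membered ring. In the forward step a vinyl radical at C11, held on O6 through a bromoallyl acetal, adds 5-exo to C7 of a C7=C8 ring alkene, and the C8 radical is trapped by dioxygen to give lactol ether A1.
- For: the five-membered ring, the exocyclic methylene and the C8 oxygen arrive in one operation, the cis fusion is enforced by the tether, and no enolisable ketone ever stands next to C7. On that last point it is stronger than the chosen route.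
- Against: it presupposes the ten-membered ring with both Z alkenes and a third alkene at C7=C8, so the hardest problem is left open. The C8 radical in a flexible ring is captured by oxygen without facial control. Transannular addition to C1=C10 and hydrogen shifts can compete, and the lactol must still be oxidised.
- Comparison: the chosen strategy obtains the ring and both alkenes from rigid six-membered rings and sets C8 by chelation, at the price of extra redox steps after the ring is opened.

**Alternative 2:** The ring is disconnected at C5–C6 and the lactone at its C–O bond. A vinylchromium species generated at C5 with CrCl2/NiCl2 adds to a C6 aldehyde, and the alkoxide closes onto an acrylate ester to give A2.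
- For: it is convergent, all ring oxygens are already differentiated, and there is no sensitive diketone and little redox work after ring closure. On step economy after ring formation it is as strong as or stronger than the chosen route.
- Against: closing a ten-membered ring by intramolecular addition fights strain and entropy and needs high dilution and excess chromium. C6 is created in the macrocyclisation under substrate control that cannot be predicted with confidence. The aldehyde carries an epimerisable C7 centre, and the open-chain precursor with C3, C7, C8 and C9 and two Z trisubstituted alkenes must be built by acyclic stereocontrol.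
- Comparison: the chosen strategy forms the ring by expansion of a strain-free bicycle and takes C6 from a resolved fragment. It offers certainty of ring formation and alkene geometry in place of convergence.

**Alternative 3:** C7–C8 is disconnected, with the carbocycle traced back to a thirteen-membered keto ether in which O8 is tied to C13. A boron enolate at C8 undergoes a [2,3]-Wittig shift onto the butenolide, forming C7–C8, breaking O8–C13 and contracting the ring to give A3.
- For: one step creates the carbocycle, C7, C8, the C8 hydroxyl and the methylene lactone, and a thirteen-membered ring is easier to close than a ten-membered one. Conceptually it is the most economical way to the lactone region.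
- Against: C7 and C8 are decided together by enolate geometry and by the folding of a large ring, with no independent handle. [1,2]-Shift and β-elimination are known competitors of such enolate rearrangements. The product still needs a stereoselective reduction at C9 next to a free hydroxyl, and the macrocyclic ether has to be made first.
- Comparison: the chosen strategy uses only established reaction types for ring construction and lets a geometric constraint, not a conformational preference, decide C7.

Key step: step 17

## Route

Step 1
Reactants: 1 toluene cis-dihydrodiol, (1S,2R)-3-methylcyclohexa-3,5-diene-1,2-diol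
Product: 2 4-methoxybenzylidene acetal of 1 (cis-fused dihydro-1,3-benzodioxole, both epimers at the acetal carbon)
Conditions: 4-MeOC6H4CH(OMe)2, PPTS (cat.), CH2Cl2, 0 °C
Reagents that add atoms: 4-methoxybenzaldehyde dimethyl acetal, COC(OC)c1ccc(OC)cc1
Why: Acid-catalysed transacetalisation of the cis-diol gives the cis-fused dioxolane; a weak acid at low temperature avoids dehydration of the dienediol to a cresol, and the acetal is the handle that lets O8 and O9 be told apart.

Step 2
Reactants: 2 4-methoxybenzylidene acetal
Product: 3 (1S,6R)-6-[(4-methoxybenzyl)oxy]-5-methylcyclohexa-2,4-dien-1-ol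
Conditions: i-Bu2AlH, CH2Cl2, −78 → 0 °C; Rochelle salt work-up
Reagents that add atoms: none
Why: Reductive opening of the aryl acetal: aluminium binds the less hindered oxygen (O8, remote from the methyl-bearing carbon) and hydride is delivered to the oxocarbenium ion left on O9, so the PMB group should end on O9 and the O8 hydroxyl is freed.

Step 3
Reactants: 3 dienol PMB ether
Product: 4 (1R,2R,3R,6S)-3-[(4-methoxybenzyl)oxy]-4-methyl-7-oxabicyclo[4.1.0]hept-4-en-2-ol (epoxide at C2–C3 of the germacrane numbering, cis to the hydroxyl)
Conditions: VO(acac)2 (cat.), t-BuOOH, CH2Cl2, 0 °C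
Reagents that add atoms: tert-butyl hydroperoxide, CC(C)(C)OO
Why: Hydroxyl-directed epoxidation: the vanadium alkoxide of the C8 hydroxyl delivers oxygen only to the adjacent C2=C3 alkene, while C1=C10 has no free allylic hydroxyl; the epoxide configuration is of no consequence because both carbons lose it in step 5.

Step 4
Reactants: 4 epoxy alcohol
Product: 5 triethylsilyl ether of 4
Conditions: Et3SiCl, imidazole, DMF, 0 °C → rt
Reagents that add atoms: chlorotriethylsilane, CC[Si](Cl)(CC)CC
Why: Standard silylation of the secondary alcohol under base-buffered conditions that spare the acid-sensitive vinyl epoxide.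

Step 5
Reactants: 5 silylated vinyl epoxide
Product: 6 (2R,3R)-3-[(4-methoxybenzyl)oxy]-4-methyl-2-[(triethylsilyl)oxy]cyclohex-4-en-1-one (C3 ketone of ring B)
Conditions: Pd(PPh3)4 (5 mol%), THF, rt
Reagents that add atoms: none
Why: Zerovalent palladium opens the vinyl epoxide to a π-allylpalladium alkoxide and moves the carbinol hydrogen to C2 (the known isomerisation of 1,3-diene monoepoxides to β,γ-unsaturated ketones); this gives the C3 carbonyl with C2 as CH2 and C1=C10 in place, and no base is present to pull the alkene into conjugation.

Step 6
Reactants: 7 acrolein; 8 1-propynylmagnesium bromide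
Product: 9 rac-hex-1-en-4-yn-3-ol
Conditions: THF, −78 → 0 °C; NH4Cl (aq)
Reagents that add atoms: none
Why: 1,2-Addition of an alkynyl Grignard reagent to the enal at low temperature; the carbinol carbon becomes C6, the vinyl group supplies C7 and the propynyl group supplies C5, C4 and C15.

Step 7
Reactants: 9 rac-hex-1-en-4-yn-3-ol
Product: 11 rac-(4Z)-5-iodohexa-1,4-dien-3-ol, via sodium alkenylalanate 10 (not isolated)
Conditions: NaAlH2(OCH2CH2OMe)2, THF, 0 °C; EtOAc; then I2, −78 °C
Reagents that add atoms: iodine, II
Why: Alkoxide-directed trans-hydroalumination of the propargylic alcohol puts aluminium on the distal alkyne carbon (C4) and hydrogen on C5, and iodinolysis with retention gives the iodoalkene in which C6 and iodine are cis, the geometry required for the Z C4=C5 alkene.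

Step 8
Reactants: 11 rac-(4Z)-5-iodohexa-1,4-dien-3-ol
Product: 12 (3S,4Z)-5-iodohexa-1,4-dien-3-ol
Conditions: Ti(OiPr)4 (1 equiv), L-(+)-diisopropyl tartrate (1.2 equiv), t-BuOOH (0.6 equiv), 4 Å MS, CH2Cl2, −20 °C, stopped a little beyond half conversion
Reagents that add atoms: none
Why: Sharpless kinetic resolution of a secondary allylic alcohol: with the L-(+)-tartrate the R enantiomer is epoxidised at its vinyl group much faster, and the S alcohol, whose bulky iodoalkenyl group would sit against the catalyst, should be recovered; the electron-poor Z iodoalkene is not epoxidised.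

Step 9
Reactants: 12 (3S,4Z)-5-iodohexa-1,4-dien-3-ol
Product: 13 triethyl{[(3S,4Z)-5-iodohexa-1,4-dien-3-yl]oxy}silane
Conditions: Et3SiCl, imidazole, CH2Cl2, 0 °C
Reagents that add atoms: chlorotriethylsilane, CC[Si](Cl)(CC)CC
Why: Silyl protection so that the halogen–metal exchange of the next step gives a single, soluble alkenyl nucleophile.

Step 10
Reactants: 13 alkenyl iodide silyl ether; 6 ring B ketone
Product: 16 ring B tertiary carbinol carrying the (2Z,4S)-4-(triethylsilyloxy)hexa-2,5-dien-2-yl chain at C3 (C3–OH, C8–OSiEt3 and C9–OPMB all cis), via alkenyllithium 14 (not isolated), via alkenylcerium dichloride 15 (not isolated)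
Conditions: 13, t-BuLi (2.05 equiv), Et2O, −78 °C; CeCl3, THF, −78 °C; then 6, −78 °C; NH4Cl (aq)
Reagents that add atoms: none
Why: Iodine–lithium exchange keeps the alkene geometry, and the weakly basic organocerium reagent adds 1,2 to the easily enolised β,γ-unsaturated ketone; attack anti to the neighbouring silyloxy group and to the PMB ether should put the C3 hydroxyl cis to O8 and O9, although either C3 epimer would serve because C3 becomes trigonal again in step 17.

Step 11
Reactants: 16 bis-silyl ether
Product: 17 triol (hydroxyls at C3, C6 and C8)
Conditions: HF·pyridine, pyridine, THF, 0 °C → rt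
Reagents that add atoms: none
Why: Buffered fluoride removes both triethylsilyl ethers without ionising the doubly allylic C6 carbinol or the tertiary allylic C3 carbinol.

Step 12
Reactants: 17 triol
Product: 18 C6 acrylate
Conditions: CH2=CHCOCl (1.05 equiv), i-Pr2NEt, CH2Cl2, −78 °C
Reagents that add atoms: acryloyl chloride, C=CC(Cl)=O
Why: Acylation of the least hindered hydroxyl: C6–OH lies between two sp2 carbons, whereas C8–OH is flanked by the fully substituted C3 and by C9, and C3–OH is tertiary.

Step 13
Reactants: 18 C6 acrylate
Product: 19 C8 ketone (α-hydroxy ketone with the C3 carbinol)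
Conditions: IBX, DMSO, rt
Reagents that add atoms: none
Why: IBX oxidises the secondary hydroxyl of a 1,2-diol to the ketol without cleaving the C3–C8 bond, which other glycol-cleaving oxidants could break too early; the neutral medium protects the C9 centre next to the new carbonyl.

Step 14
Reactants: 19 keto acrylate
Product: 20 keto butenolide (4-substituted furan-2(5H)-one with C6 as its C5)
Conditions: second-generation Grubbs catalyst (5 mol%), CH2Cl2, 40 °C
Reagents that add atoms: none
Why: Ring-closing metathesis of an allylic acrylate to a butenolide; the catalyst loads at the monosubstituted vinyl group and closes the five-membered ring onto the acrylate, and the two trisubstituted alkenes do not take part.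

Step 15
Reactants: 20 keto butenolide
Product: 22 cis-fused ring A/ring B 3,8-diol with cis-fused γ-lactone, via samarium enolate 21 (not isolated)
Conditions: SmI2 (2.5 equiv), THF, MeOH (4 equiv), −78 °C; NH4Cl (aq)
Reagents that add atoms: none
Why: Ketyl–olefin cyclisation: SmI2 reduces the chelating α-hydroxy ketone to a ketyl that adds 6-exo to C7 of the butenolide, and the samarium enolate is then protonated at C11. The tether reaches C7 from C6, so the new bond can only form on the face of C5; the lactone is therefore cis-fused and C7 is fixed by C6 alone. Chelation of samarium between O8 and O3, with approach anti to the C9 ether, should give the cis ring-fusion diol.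

Step 16
Reactants: 22 diol lactone
Product: 25 α-methylene diol lactone, via Mannich base 23 (not isolated), via trimethylammonium iodide 24 (not isolated)
Conditions: LDA (3.3 equiv), THF, −78 → −40 °C; CH2=NMe2+ I−, −78 °C → rt; then MeI, MeOH, rt; NaHCO3 (aq), CH2Cl2
Reagents that add atoms: Eschenmoser's salt, C=[N+](C)C.[I-]
Why: Aminomethylation of the lactone enolate, quaternisation and elimination (α-methylenation); the two tertiary alkoxides are inert spectators, and placing this step before the ring is opened keeps enolate chemistry away from the later diketone and esters.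

Step 17
Reactants: 25 α-methylene diol lactone
Product: 27 ten-membered C3,C8-diketone, via cyclic lead diolate 26 (not isolated)
Conditions: Pb(OAc)4 (1.1 equiv), K2CO3, CH2Cl2, −20 → 0 °C; used at once
Reagents that add atoms: none
Why: Tetravalent lead exchanges two acetates for the two tertiary hydroxyls to give the five-membered cyclic lead diolate 26, which fragments in a concerted two-electron process that breaks C3–C8, forms the C3 and C8 carbonyls and releases Pb(OAc)2. The closest known reaction is the Criegee cleavage of cis-decalin-9,10-diols to cyclodecane-1,6-diones. The ten-membered ring is not closed by bond formation but unveiled by ring expansion, through scission of the bond shared by ring A and ring B. No stereocentre is created: C6, C7 and C9 are carried over, and C3 and C8 become trigonal. Each trisubstituted alkene was the ring alkene of a cyclohexene, so C4=C5 and C1=C10 must emerge Z. The step needs chemoselectivity for the glycol over three alkenes, the PMB ether and the lactone, and the cis disposition of the hydroxyls set in step 15 secures it, because cyclic ester formation is then far faster than any attack of the oxidant on an alkene. It also needs the C7 and C9 centres beside the new C8 carbonyl to survive, which the carbonate buffer, the low temperature and immediate use in step 18 are meant to secure.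

Step 18
Reactants: 27 ten-membered diketone
Product: 28 (8S)-alcohol with the C3 enone intact
Conditions: Zn(BH4)2 (0.6 equiv), Et2O, −78 °C
Reagents that add atoms: none
Why: Chelation-controlled (Cram chelate) reduction: zinc bridges the C8 carbonyl and the C9 PMB ether, which activates this ketone over the less electrophilic C3 enone, and hydride arrives anti to the C10 substituent to give the 8,9-anti alcohol; in ether at low temperature the borohydride should not add to the α-methylene lactone.

Step 19
Reactants: 28 keto alcohol
Product: 29 (3S,8S)-diol
Conditions: (R)-2-methyl-CBS-oxazaborolidine (1 equiv), catecholborane (2 equiv), toluene, −78 °C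
Reagents that add atoms: none
Why: Corey–Bakshi–Shibata reduction: the α-branched alkenyl side (C4) acts as the large group and the C2 methylene as the small one, so the R catalyst should deliver hydride to give the 3S allylic alcohol by reagent control; catecholborane at this temperature leaves the lactone and alkenes alone.

Step 20
Reactants: 29 diol
Product: 30 C3 acetate with free C8 hydroxyl
Conditions: Ac2O (1.1 equiv), pyridine, DMAP (cat.), CH2Cl2, −20 °C
Reagents that add atoms: acetic anhydride, CC(=O)OC(C)=O
Why: Selective acetylation of the less hindered allylic C3 hydroxyl; the C8 hydroxyl lies between two branched carbons and is hydrogen-bonded to the PMB ether oxygen.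

Step 21
Reactants: 31 angelic acid
Product: 32 (2Z)-2-methylbut-2-en-1-ol
Conditions: LiAlH4, Et2O, 0 °C
Reagents that add atoms: none
Why: Hydride reduction of the unsaturated acid to the allylic alcohol; the low temperature and absence of acid preserve the Z geometry.

Step 22
Reactants: 32 (2Z)-2-methylbut-2-en-1-ol
Product: 33 [(2S,3R)-2,3-dimethyloxiran-2-yl]methanol
Conditions: Ti(OiPr)4 (cat.), L-(+)-diisopropyl tartrate (cat.), t-BuOOH, 4 Å MS, CH2Cl2, −20 °C
Reagents that add atoms: tert-butyl hydroperoxide, CC(C)(C)OO
Why: Sharpless asymmetric epoxidation: the L-(+)-tartrate delivers oxygen to the face that gives the 2S epoxy alcohol, the same sense as with simple E allylic alcohols, and the Z geometry is carried over as the cis relationship of the C3 methyl and the CH2OH group.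

Step 23
Reactants: 33 epoxy alcohol
Product: 35 (2R,3R)-2,3-dimethyloxirane-2-carboxylic acid, via epoxy aldehyde 34 (not isolated)
Conditions: TEMPO (cat.), PhI(OAc)2, MeCN/H2O, 0 °C → rt
Reagents that add atoms: water, O
Why: Oxoammonium-catalysed oxidation of the primary alcohol through the aldehyde hydrate to the acid under near-neutral conditions that leave the epoxide intact; the C2 descriptor changes from S to R only because the priorities change.

Step 24
Reactants: 30 C3 acetate; 35 epoxy acid
Product: 37 C8 epoxyangelate PMB ether, via mixed anhydride 36 (not isolated)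
Conditions: 35, 2,4,6-Cl3C6H2COCl, Et3N, THF, rt; then 30, DMAP, toluene, 40 °C
Reagents that add atoms: none
Why: Yamaguchi esterification: DMAP attacks the mixed anhydride of the hindered acid at the epoxy acyl carbon, and the acylpyridinium ion acylates the single free hydroxyl at C8; the substrate no longer holds an enolisable ketone, so the forcing conditions are tolerable.

Step 25
Reactants: 37 PMB ether
Product: 38 CNP0299903.1 (target)
Conditions: DDQ, CH2Cl2/pH 7 buffer, 0 °C
Reagents that add atoms: none
Why: Oxidative removal of the PMB ether under neutral buffered conditions, which avoids migration of the C8 ester to the freed C9 hydroxyl and spares the epoxide, the acetate and the α-methylene lactone.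

## Compound list

1 | toluene cis-dihydrodiol, (1S,2R)-3-methylcyclohexa-3,5-diene-1,2-diol | CC1=CC=C[C@H](O)[C@@H]1O | starting material
2 | 4-methoxybenzylidene acetal of 1 (cis-fused, both acetal epimers) | CC1=CC=C[C@@H]2OC(c3ccc(OC)cc3)O[C@H]12 | intermediate
3 | (1S,6R)-6-[(4-methoxybenzyl)oxy]-5-methylcyclohexa-2,4-dien-1-ol | CC1=CC=C[C@H](O)[C@@H]1OCc2ccc(OC)cc2 | intermediate
4 | (1R,2R,3R,6S)-3-[(4-methoxybenzyl)oxy]-4-methyl-7-oxabicyclo[4.1.0]hept-4-en-2-ol | CC1=C[C@@H]2O[C@@H]2[C@H](O)[C@@H]1OCc3ccc(OC)cc3 | intermediate
5 | triethylsilyl ether of 4 | CC1=C[C@@H]2O[C@@H]2[C@H](O[Si](CC)(CC)CC)[C@@H]1OCc3ccc(OC)cc3 | intermediate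
6 | (2R,3R)-3-[(4-methoxybenzyl)oxy]-4-methyl-2-[(triethylsilyl)oxy]cyclohex-4-en-1-one | CC1=CCC(=O)[C@H](O[Si](CC)(CC)CC)[C@@H]1OCc2ccc(OC)cc2 | intermediate
7 | acrolein | C=CC=O | starting material
8 | 1-propynylmagnesium bromide | CC#C[Mg]Br | starting material
9 | rac-hex-1-en-4-yn-3-ol | C=CC(O)C#CC | intermediate
10 | sodium alkenylalanate (five-membered oxa-aluminate from 9) | C=CC1O[Al-](OCCOC)(OCCOC)C(C)=C1.[Na+] | intermediate
11 | rac-(4Z)-5-iodohexa-1,4-dien-3-ol | C=CC(O)/C=C(\I)C | intermediate
12 | (3S,4Z)-5-iodohexa-1,4-dien-3-ol | O[C@@H](C=C)/C=C(\I)C | intermediate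
13 | triethyl{[(3S,4Z)-5-iodohexa-1,4-dien-3-yl]oxy}silane | CC[Si](CC)(CC)O[C@@H](C=C)/C=C(\I)C | intermediate
14 | alkenyllithium from 13 | CC[Si](CC)(CC)O[C@@H](C=C)/C=C(\[Li])C | intermediate
15 | alkenylcerium dichloride from 14 | CC[Si](CC)(CC)O[C@@H](C=C)/C=C(\[Ce](Cl)Cl)C | intermediate
16 | ring B tertiary carbinol with (2Z,4S)-4-(triethylsilyloxy)hexa-2,5-dien-2-yl chain at C3; C3–OH, C8–OSiEt3, C9–OPMB all cis | CC1=CC[C@@](O)(/C(C)=C\[C@@H](O[Si](CC)(CC)CC)C=C)[C@H](O[Si](CC)(CC)CC)[C@@H]1OCc2ccc(OC)cc2 | intermediate
17 | triol (C3, C6, C8 hydroxyls) | CC1=CC[C@@](O)(/C(C)=C\[C@@H](O)C=C)[C@H](O)[C@@H]1OCc2ccc(OC)cc2 | intermediate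
18 | C6 acrylate of 17 | CC1=CC[C@@](O)(/C(C)=C\[C@@H](OC(=O)C=C)C=C)[C@H](O)[C@@H]1OCc2ccc(OC)cc2 | intermediate
19 | C8 ketone (α-hydroxy ketone) acrylate | CC1=CC[C@@](O)(/C(C)=C\[C@@H](OC(=O)C=C)C=C)C(=O)[C@@H]1OCc2ccc(OC)cc2 | intermediate
20 | keto butenolide | CC1=CC[C@@](O)(/C(C)=C\[C@H]2OC(=O)C=C2)C(=O)[C@@H]1OCc3ccc(OC)cc3 | intermediate
21 | samarium enolate of the cyclised lactone | O[C@]12C(C)=C[C@H]3OC(O[Sm](I)I)=C[C@H]3[C@@]1(O[Sm](I)I)[C@H](OCc4ccc(OC)cc4)C(C)=CC2 | intermediate
22 | cis-fused ring A/ring B 3,8-diol with cis-fused γ-lactone (C11 as CH2) | O[C@]12C(C)=C[C@H]3OC(=O)C[C@H]3[C@@]1(O)[C@H](OCc4ccc(OC)cc4)C(C)=CC2 | intermediate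
23 | Mannich base (C11 dimethylaminomethyl lactone) | O[C@]12C(C)=C[C@H]3OC(=O)C(CN(C)C)[C@H]3[C@@]1(O)[C@H](OCc4ccc(OC)cc4)C(C)=CC2 | intermediate
24 | trimethylammonium iodide of 23 | O[C@]12C(C)=C[C@H]3OC(=O)C(C[N+](C)(C)C)[C@H]3[C@@]1(O)[C@H](OCc4ccc(OC)cc4)C(C)=CC2.[I-] | intermediate
25 | α-methylene diol lactone (substrate of the glycol scission) | O[C@]12C(C)=C[C@H]3OC(=O)C(=C)[C@H]3[C@@]1(O)[C@H](OCc4ccc(OC)cc4)C(C)=CC2 | intermediate
26 | cyclic lead diacetate diolate of 25 | CC(=O)O[Pb]1(OC(C)=O)O[C@]23C(C)=C[C@H]4OC(=O)C(=C)[C@H]4[C@@]2(O1)[C@H](OCc5ccc(OC)cc5)C(C)=CC3 | intermediate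
27 | ten-membered C3,C8-diketone with Z C1=C10 and Z C4=C5, C9 PMB ether, α-methylene lactone | C=C1C(=O)O[C@@H]2/C=C(/C)C(=O)C/C=C(/C)[C@@H](OCc3ccc(OC)cc3)C(=O)[C@H]12 | intermediate
28 | (8S)-hydroxy C3-enone | C=C1C(=O)O[C@@H]2/C=C(/C)C(=O)C/C=C(/C)[C@@H](OCc3ccc(OC)cc3)[C@@H](O)[C@H]12 | intermediate
29 | (3S,8S)-diol | C=C1C(=O)O[C@@H]2/C=C(/C)[C@@H](O)C/C=C(/C)[C@@H](OCc3ccc(OC)cc3)[C@@H](O)[C@H]12 | intermediate
30 | C3 acetate, C8 hydroxyl free | C=C1C(=O)O[C@@H]2/C=C(/C)[C@@H](OC(C)=O)C/C=C(/C)[C@@H](OCc3ccc(OC)cc3)[C@@H](O)[C@H]12 | intermediate
31 | angelic acid | C/C=C(/C)C(O)=O | starting material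
32 | (2Z)-2-methylbut-2-en-1-ol | C/C=C(/C)CO | intermediate
33 | [(2S,3R)-2,3-dimethyloxiran-2-yl]methanol | OC[C@]1(C)O[C@@H]1C | intermediate
34 | (2R,3R)-2,3-dimethyloxirane-2-carbaldehyde | O=C[C@]1(C)O[C@@H]1C | intermediate
35 | (2R,3R)-2,3-dimethyloxirane-2-carboxylic acid | OC(=O)[C@]1(C)O[C@@H]1C | intermediate
36 | mixed anhydride of 35 with 2,4,6-trichlorobenzoic acid | O=C(OC(=O)[C@]1(C)O[C@@H]1C)c1c(Cl)cc(Cl)cc1Cl | intermediate
37 | C9 PMB ether of the target | C=C1C(=O)O[C@@H]2/C=C(/C)[C@@H](OC(C)=O)C/C=C(/C)[C@@H](OCc3ccc(OC)cc3)[C@@H](OC(=O)[C@]3(C)O[C@@H]3C)[C@H]12 | intermediate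
38 | CNP0299903.1 | C=C1C(=O)O[C@@H]2/C=C(/C)[C@@H](OC(C)=O)C/C=C(/C)[C@@H](O)[C@@H](OC(=O)[C@]3(C)O[C@@H]3C)[C@H]12 | target

## Step count and least certain steps

Total: 25 steps. Longest linear sequence: 18 steps (steps 1–5, 10–20, 24 and 25, from 1). The side branches are steps 6–9 (alkenyl iodide) and steps 21–23 (epoxy acid).

**Step 17 (key step).** As it forms, the 1,6-diketone can enolise at C2, C7 or C9 under the acetic acid set free or the buffer. This would lead to transannular aldol closure, movement of the C1=C10 alkene into conjugation, or epimerisation at C7 or C9; excess oxidant could also acetoxylate next to the new carbonyls. Fallback: the diketone is not isolated. Setting out from 25, the scission is run at −78 °C and the cold, filtered solution is added directly to Zn(BH4)2 in ether, so that the C8 carbonyl is reduced before the mixture is warmed. The route is rejoined at 28 and no new compound is made.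

**Step 15.** The ketyl may lose one of its α-oxygen substituents by reductive cleavage, or be reduced to the alcohol, before it closes the ring, because a second electron transfer competes with the 6-exo addition. Closure to a trans diol is a lesser risk. Fallback, a polar annulation from triol 17: both secondary hydroxyls are oxidised with IBX to the cross-conjugated dienone diketone F1. Base-catalysed addition of dimethyl malonate to the vinyl ketone terminus, with aldol closure of the C7 enolate onto the C8 ketone in the same flask, should give annulated keto diester F2 with the C7 side chain in the thermodynamically preferred position. NaBH4/CeCl3 reduction of the enone carbonyl and lactonisation give lactone ester F3. Saponification followed by decarboxylative Mannich methylenation (aqueous CH2O, Et2NH) returns to 25. In this reserve route C6 and C7 rest on thermodynamic and hydride-face control within the bicycle and no longer on the resolved C6 centre, which is why it is not the first choice.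

**Step 5.** The π-allylpalladium intermediate may lose a hydrogen from the C14 methyl to give a dienol instead of transferring the carbinol hydrogen, or the β,γ-enone may drift into conjugation on prolonged contact with the catalyst. Fallback from 5: palladium-catalysed hydrogenolysis of the vinyl epoxide (Pd2(dba)3, n-Bu3P, HCO2H/Et3N) delivers hydride to the allylic carbon C2 and should give homoallylic alcohol F4. Dess–Martin oxidation of F4 then rejoins the route at 6.

**Step 18.** Hydride may also reach the C3 enone, which would lose chemoselectivity; it may add in conjugate fashion to the α-methylene lactone; or it may approach the carbonyl outside the chelate and give the 8-epimer. Fallback: the methylene is introduced only after the reductions. Setting out from 22 (step 16 omitted), Pb(OAc)4 scission gives methylene-free diketone F5. Zn(BH4)2 reduction gives alcohol F6 and oxazaborolidine reduction gives diol F7. Et3SiOTf/2,6-lutidine gives bis-silyl ether F8. LDA, Eschenmoser's salt, then MeI and NaHCO3 give α-methylene bis-silyl ether F9, and HF·pyridine rejoins the route at 29.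

**Step 20.** Acetylation may not discriminate well enough between the two secondary hydroxyls, and the free C8 hydroxyl could engage the lactone carbonyl under basic conditions. Fallback from 28: the C8 hydroxyl is silylated (Et3SiOTf, 2,6-lutidine) to F10, the C3 ketone is reduced with the oxazaborolidine to F11, the C3 hydroxyl is acetylated to F12, and HF·pyridine removes the silyl group to rejoin the route at 30.

## Further compounds

F0 | step 17 | none | none
F1 | step 15 | dienone diketone from 17 (C6 and C8 ketones) | CC1=CC[C@@](O)(/C(C)=C\C(=O)C=C)C(=O)[C@@H]1OCc2ccc(OC)cc2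
F2 | step 15 | annulated keto diester (ring A closed, C6 ketone, C7 bearing CH2CH(CO2Me)2) | O[C@]12C(C)=CC(=O)[C@@H](CC(C(=O)OC)C(=O)OC)[C@@]1(O)[C@H](OCc3ccc(OC)cc3)C(C)=CC2
F3 | step 15 | C11 methoxycarbonyl lactone | O[C@]12C(C)=C[C@H]3OC(=O)C(C(=O)OC)[C@H]3[C@@]1(O)[C@H](OCc4ccc(OC)cc4)C(C)=CC2
F4 | step 5 | homoallylic alcohol (C3 hydroxyl, C2 methylene) | CC1=CC[C@H](O)[C@H](O[Si](CC)(CC)CC)[C@@H]1OCc2ccc(OC)cc2
F5 | step 18 | ten-membered C3,C8-diketone without the exocyclic methylene | C1C(=O)O[C@@H]2/C=C(/C)C(=O)C/C=C(/C)[C@@H](OCc3ccc(OC)cc3)C(=O)[C@H]12
F6 | step 18 | (8S)-hydroxy C3-enone without the exocyclic methylene | C1C(=O)O[C@@H]2/C=C(/C)C(=O)C/C=C(/C)[C@@H](OCc3ccc(OC)cc3)[C@@H](O)[C@H]12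
F7 | step 18 | (3S,8S)-diol without the exocyclic methylene | C1C(=O)O[C@@H]2/C=C(/C)[C@@H](O)C/C=C(/C)[C@@H](OCc3ccc(OC)cc3)[C@@H](O)[C@H]12
F8 | step 18 | 3,8-bis(triethylsilyl) ether of F7 | C1C(=O)O[C@@H]2/C=C(/C)[C@@H](O[Si](CC)(CC)CC)C/C=C(/C)[C@@H](OCc3ccc(OC)cc3)[C@@H](O[Si](CC)(CC)CC)[C@H]12
F9 | step 18 | α-methylene lactone 3,8-bis(triethylsilyl) ether | C=C1C(=O)O[C@@H]2/C=C(/C)[C@@H](O[Si](CC)(CC)CC)C/C=C(/C)[C@@H](OCc3ccc(OC)cc3)[C@@H](O[Si](CC)(CC)CC)[C@H]12
F10 | step 20 | C8 triethylsilyl ether of 28 | C=C1C(=O)O[C@@H]2/C=C(/C)C(=O)C/C=C(/C)[C@@H](OCc3ccc(OC)cc3)[C@@H](O[Si](CC)(CC)CC)[C@H]12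
F11 | step 20 | (3S)-alcohol with C8 triethylsilyl ether | C=C1C(=O)O[C@@H]2/C=C(/C)[C@@H](O)C/C=C(/C)[C@@H](OCc3ccc(OC)cc3)[C@@H](O[Si](CC)(CC)CC)[C@H]12
F12 | step 20 | C3 acetate with C8 triethylsilyl ether | C=C1C(=O)O[C@@H]2/C=C(/C)[C@@H](OC(C)=O)C/C=C(/C)[C@@H](OCc3ccc(OC)cc3)[C@@H](O[Si](CC)(CC)CC)[C@H]12
A1 | alternative 1 | cis-fused α-methylene lactol ethyl ether with free C8 hydroxyl and C9 triethylsilyl ether | C=C1[C@@H](OCC)O[C@@H]2/C=C(/C)[C@@H](OC(C)=O)C/C=C(/C)[C@@H](O[Si](CC)(CC)CC)[C@@H](O)[C@H]12
A2 | alternative 2 | protected ten-membered α-methylene lactone (C8 PMB ether, C9 triethylsilyl ether) | C=C1C(=O)O[C@@H]2/C=C(/C)[C@@H](OC(C)=O)C/C=C(/C)[C@@H](O[Si](CC)(CC)CC)[C@@H](OCc3ccc(OC)cc3)[C@H]12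
A3 | alternative 3 | ten-membered C9 ketone with free C8 hydroxyl and α-methylene lactone | C=C1C(=O)O[C@@H]2/C=C(/C)[C@@H](OC(C)=O)C/C=C(/C)C(=O)[C@@H](O)[C@H]12
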